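**Retrosynthetic overview**

1. Feature (germacrane numbering): C1 and C6 are both carbinol carbons, lie 1,6 across the ten-membered ring, and each adjoins a Z trisubstituted olefin (C9=C10 with C14, C4=C5 with C15). A C1–C6 bond therefore gives a cis-fused bicyclo[4.4.0]decadiene 1,6-diol whose ring B (C6, C7, C8, C9, C10, C1) is the ring of (R)-carvone with C7 already correct.
2. Key disconnection: Pb(OAc)4 cleaves the C1–C6 ring-fusion glycol and opens both six-membered rings into the (4Z,9Z)-cyclodeca-4,9-diene-1,6-dione.
3. After it: one CBS reduction sets C1 and C6, and the 6,12-lactone is closed by oxidative lactonisation of the C6/C12 diol.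
4. Ring A (C1, C2, C3, C4, C5, C6): amide-enolate addition at C1, alkenyllithium acylation (C3–C4), and ring-closing metathesis of a C6 vinyl group onto the C4 methylene.
5. Order of rings: ring B (chiral pool; C12, C6 and C8 oxidised, C6 made quaternary), ring A (metathesis), ten-membered ring (glycol cleavage), lactone last.

Key step: step 17

Remark 1: germacrane numbering is used for all intermediates (carvone C1, C2, C3, C4, C5, C6 = C1, C10, C9, C8, C7, C6; side-chain carbons C11, C12 (oxygenated), C13 (methylene)); syn and anti refer to the C7 side chain on ring B.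

Remark 2: C12 is kept as a TBS-protected allylic alcohol until the ten-membered ring is open, because an acrylic ester or acid at C7 is cis to the tertiary C6 hydroxyl of the bicycle and is prone to lactonise onto it and mask the glycol, and would not survive the enolate and organolithium steps; O15 carries TBDPS so that O12 can be freed first.

**Route**

Step 1
Reactants: 1 (R)-carvone
Product: 2 (R)-10-hydroxycarvone (12-hydroxy in germacrane numbering)
Conditions: SeO2 (cat.), t-BuOOH, CH2Cl2, rt
Reagents that add atoms: selenium dioxide, O=[Se]=O (oxygen carrier); tert-butyl hydroperoxide, CC(C)(C)OO (terminal oxidant)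
Why: SeO2/t-BuOOH allylic hydroxylation (ene reaction, then 2,3-sigmatropic shift) should occur at the methyl group of the electron-rich 1,1-disubstituted olefin, because the ring olefin is deactivated by conjugation with the ketone; C7 is not touched.

Step 2
Reactants: 2 (R)-10-hydroxycarvone
Product: 3 12-O-TBS ether of 2
Conditions: TBSCl, imidazole, CH2Cl2, 0 °C → rt
Reagents that add atoms: tert-butyl(chloro)dimethylsilane, CC(C)(C)[Si](C)(C)Cl
Why: Silylation of the primary allylic alcohol masks O12 through all base and organometallic steps.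

Step 3
Reactants: 3 12-O-TBS ether of 2
Product: 6 6-hydroxy ketone, via trimethylsilyl dienol ether 4 (not isolated), via 6-silyloxy ketone 5 (not isolated)
Conditions: LiN(i-Pr)2, TMSCl, THF, −78 °C; mCPBA, CH2Cl2, 0 °C; citric acid, MeOH, rt
Reagents that add atoms: 3-chloroperbenzoic acid, OOC(=O)c1cccc(Cl)c1
Why: Rubottom oxidation: kinetic deprotonation at C6 gives the cross-conjugated silyl dienol ether, the peracid adds anti to the C7 side chain, and silyl shift then methanolysis give the 6-hydroxy ketone; the C6 configuration is of no consequence because it is erased in step 5.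

Step 4
Reactants: 6 6-hydroxy ketone
Product: 7 6-O-(2-methoxypropan-2-yl) (MOP) ether
Conditions: 2-methoxypropene, pyridinium p-toluenesulfonate (cat.), CH2Cl2, 0 °C
Reagents that add atoms: 2-methoxypropene, COC(C)=C
Why: Acid-catalysed addition of the alcohol to the enol ether gives a mixed ketal that is base-stable, cannot migrate in the enolate as a silyl group could, and later leaves under very mild acid.

Step 5
Reactants: 7 MOP ether; 8 acetaldehyde
Product: 10 6-(1-hydroxyethyl) aldol adduct, via lithium enolate 9 (not isolated)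
Conditions: LiN(i-Pr)2, THF, −78 °C; then 8, −78 °C; aq. NH4Cl
Reagents that add atoms: none
Why: Aldol addition of the tetrasubstituted α-alkoxy enolate: C6 is planar in 9 and acetaldehyde should add anti to the C7 side chain, which sets the quaternary C6 with the carbon arm anti and O6 syn to that chain; both carbinol epimers are carried on.

Step 6
Reactants: 10 6-(1-hydroxyethyl) aldol adduct
Product: 11 6-vinyl enone
Conditions: Burgess reagent (MeO2CN(−)SO2N(+)Et3), toluene, 60 °C
Reagents that add atoms: none
Why: Burgess dehydration (syn elimination of the sulfamate) can take a hydrogen only from the methyl group because C6 is quaternary, so the C6 vinyl group (future C5) is formed without touching C6 or C7.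

Step 7
Reactants: 11 6-vinyl enone
Product: 14 8-hydroxy enone, via linear silyl dienol ether 12 (not isolated), via epoxy silyl enol ether 13 (not isolated)
Conditions: LiN(i-Pr)2, TMSCl, THF, −78 → 0 °C; dimethyldioxirane, acetone/CH2Cl2, −78 °C; K2CO3, MeOH, 0 °C
Reagents that add atoms: dimethyldioxirane, CC1(C)OO1
Why: Vinylogous Rubottom oxidation: with C6 quaternary only the γ-hydrogens at C8 can be removed, the linear dienol ether should be epoxidised at its remote C8=C9 bond anti to the C7 side chain, and methanolysis opens the epoxide to the γ-hydroxy enone; the anti 8-configuration is corrected in steps 9 and 10.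

Step 8
Reactants: 14 8-hydroxy enone; 15 N-methoxy-N-methylacetamide
Product: 17 C1 adduct (β-hydroxy Weinreb amide), via lithium amide enolate 16 (not isolated)
Conditions: 15, LiN(i-Pr)2 (excess), THF, −78 °C; then 14, −78 °C; aq. NH4Cl at −78 °C
Reagents that add atoms: none
Why: Aldol-type 1,2-addition of the amide enolate to the enone carbonyl (one equivalent is taken up by the 8-hydroxyl): Felkin–Anh attack anti to the axial C6–O bond, which is also the face away from the C7 side chain, should place the C2 arm syn to the C6 vinyl group and O1 cis to O6.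

Step 9
Reactants: 17 C1 adduct
Product: 18 8-ketone
Conditions: Dess–Martin periodinane, NaHCO3, CH2Cl2, 0 °C → rt
Reagents that add atoms: none
Why: Dess–Martin oxidation converts the only secondary alcohol into the enone (the tertiary C1 hydroxyl is inert and no free 1,2-diol is present), so that C8 can be reset.

Step 10
Reactants: 18 8-ketone
Product: 19 8-alcohol syn to the C7 side chain
Conditions: LiBH(s-Bu)3, THF, −78 °C; aq. NH4Cl
Reagents that add atoms: none
Why: Substrate-controlled 1,2-reduction (C10 is fully substituted, so no conjugate reduction): the bulky hydride should attack C8 from the face opposite the adjacent C7 side chain and the axial C6–O bond, giving the 8-carbinol syn to that chain as in the target.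

Step 11
Reactants: 20 2-bromoprop-2-en-1-ol
Product: 21 (2-bromoprop-2-enyloxy)(tert-butyl)diphenylsilane
Conditions: TBDPSCl, imidazole, CH2Cl2, rt
Reagents that add atoms: tert-butyl(chloro)diphenylsilane, CC(C)(C)[Si](Cl)(c1ccccc1)c1ccccc1
Why: Silylation gives the C4/C15 building block with an O15 group that outlasts the TBS ether at O12 and resists silyl migration in the derived alkenyllithium.

Step 12
Reactants: 19 8-alcohol syn to the C7 side chain; 21 (2-bromoprop-2-enyloxy)(tert-butyl)diphenylsilane
Product: 23 seco-ring A enone, via alkenyllithium 22 (not isolated)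
Conditions: 21, t-BuLi, Et2O, −78 °C; then 19, THF, −78 °C; aq. NH4Cl
Reagents that add atoms: none
Why: Bromine–lithium exchange then Weinreb ketone synthesis: the alkenyllithium (excess, two equivalents deprotonate the hydroxyls) adds once to the N-methoxy-N-methylamide, whose chelated adduct collapses only on work-up, giving the C3 ketone with the C4 methylene and O15 in place.

Step 13
Reactants: 23 seco-ring A enone
Product: 24 bicyclic enone (ring A closed)
Conditions: second-generation Grubbs catalyst (H2IMes)(PCy3)Cl2Ru=CHPh (cat.), toluene, 70 °C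
Reagents that add atoms: none
Why: Ring-closing metathesis between the C6 vinyl group and the C4 methylene is the only pairing that gives a six-membered ring, and it closes ring A as the cis-fused cyclohexenone with C4=C5 necessarily cis in the ring.

Step 14
Reactants: 24 bicyclic enone; 25 tiglic acid
Product: 27 8-tiglate, via mixed anhydride 26 (not isolated)
Conditions: 25, 2,4,6-trichlorobenzoyl chloride, Et3N, toluene, rt; then 24, DMAP, rt
Reagents that add atoms: none
Why: Yamaguchi esterification acylates the only secondary hydroxyl (O8) with retention and without the ketene pathway that can deconjugate tigloyl chloride; the tertiary C1 hydroxyl does not react.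

Step 15
Reactants: 27 8-tiglate
Product: 29 1,3,6-triol, via 3-hydroxy MOP ether 28 (not isolated)
Conditions: Et2BOMe, THF/MeOH, rt → −78 °C; NaBH4, −78 °C; then pyridinium p-toluenesulfonate, MeOH, 0 °C
Reagents that add atoms: none
Why: Narasaka–Prasad reduction: the diethylboron chelate between the free C1 hydroxyl and the C3 carbonyl holds both oxygens 1,3-diaxial on ring A, so external hydride reaches C3 only from outside the chelate and gives the 3-carbinol cis to O1 (3S); mild acidic methanolysis then frees boron and removes the MOP group.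

Step 16
Reactants: 29 1,3,6-triol
Product: 30 3-acetate 1,6-diol (cleavage precursor)
Conditions: Ac2O, pyridine, CH2Cl2, 0 °C → rt
Reagents that add atoms: acetic anhydride, CC(=O)OC(C)=O
Why: Acetylation without a nucleophilic catalyst esterifies only the secondary allylic 3-hydroxyl and leaves the two tertiary ring-fusion hydroxyls free for the cleavage.

Step 17
Reactants: 30 3-acetate 1,6-diol (cleavage precursor)
Product: 31 (4Z,9Z)-cyclodeca-4,9-diene-1,6-dione
Conditions: Pb(OAc)4, pyridine, CH2Cl2, −20 → 0 °C; filtered and used at once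
Reagents that add atoms: none
Why: Criegee glycol cleavage: the two cis ring-fusion hydroxyls exchange acetate on tetravalent lead to form a five-membered cyclic lead diester, which fragments in a concerted two-electron step that breaks C1–C6, forms both carbonyls and releases divalent lead. The closest known reaction type is the lead tetraacetate cleavage of decalin-9,10-diols to cyclodecane-1,6-diones. The ten-membered ring is not closed end to end but set free by scission of the bond shared by the two six-membered rings, so no medium-ring cyclisation has to be paid for. No stereocentre is created: C3, C7 and C8 are untouched and the temporary centres C1 and C6 disappear. The step needs chemoselectivity for the glycol over four olefins, two esters and two silyl ethers, which is inherent to the reagent at low temperature, and Z geometry at C4=C5 and C9=C10, which is fixed because each olefin was endocyclic in a six-membered ring. Pyridine buffers the acetic acid, and the β-acyloxy dienedione is reduced at once because it can eliminate, epimerise at C7 or close transannularly.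

Step 18
Reactants: 31 (4Z,9Z)-cyclodeca-4,9-diene-1,6-dione
Product: 32 (1S,6R)-1,6-diol
Conditions: (R)-2-methyl-CBS-oxazaborolidine, catecholborane, toluene, −78 °C; MeOH
Reagents that add atoms: none
Why: Corey–Bakshi–Shibata reduction of both enone carbonyls: with the alkenyl carbon as the large substituent at each ketone (C10 at C1, C5 at C6) the (R)-catalyst should deliver hydride to give 1S and 6R, and catecholborane at low temperature leaves olefins and esters alone.

Step 19
Reactants: 32 (1S,6R)-1,6-diol
Product: 33 1,6,12-triol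
Conditions: pyridinium p-toluenesulfonate, MeOH, rt
Reagents that add atoms: none
Why: Acid-catalysed methanolysis removes the primary TBS ether at O12, while the far more robust TBDPS ether at O15 and both esters stay.

Step 20
Reactants: 33 1,6,12-triol
Product: 35 15-O-TBDPS derivative of the target, via lactol 34 (not isolated)
Conditions: TEMPO (cat.), PhI(OAc)2, CH2Cl2, rt
Reagents that add atoms: none
Why: Oxidative lactonisation of the 1,4-diol: the oxoammonium oxidant takes the primary allylic alcohol in preference to the secondary C1 carbinol, the aldehyde is trapped by the C6 hydroxyl as the five-membered lactol, and this is oxidised on to the α-methylene-γ-butyrolactone with C6 and C7 unchanged.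

Step 21
Reactants: 35 15-O-TBDPS derivative of the target
Product: 36 target
Conditions: HF·pyridine, pyridine, THF, 0 °C → rt
Reagents that add atoms: none
Why: Buffered fluoride cleavage of the primary TBDPS ether frees O15 under mildly acidic conditions that spare the acetate, the tiglate and the α-methylene lactone and avoid base-promoted acyl migration.

**Compound list**

1 | (R)-carvone, (5R)-2-methyl-5-(prop-1-en-2-yl)cyclohex-2-en-1-one | CC1=CC[C@H](CC1=O)C(C)=C | starting material
2 | (R)-10-hydroxycarvone, (5R)-5-(3-hydroxyprop-1-en-2-yl)-2-methylcyclohex-2-en-1-one | CC1=CC[C@H](CC1=O)C(CO)=C | intermediate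
3 | 12-O-TBS ether of 2 | CC1=CC[C@H](CC1=O)C(CO[Si](C)(C)C(C)(C)C)=C | intermediate
4 | cross-conjugated trimethylsilyl dienol ether of 3 (C1–OTMS, C1=C6, C9=C10) | CC1=CC[C@H](C=C1O[Si](C)(C)C)C(CO[Si](C)(C)C(C)(C)C)=C | intermediate
5 | 6-trimethylsilyloxy ketone, O6 anti to the C7 side chain | CC1=CC[C@H]([C@H](O[Si](C)(C)C)C1=O)C(CO[Si](C)(C)C(C)(C)C)=C | intermediate
6 | 6-hydroxy ketone, 6-OH anti to the C7 side chain (the 6-epimer serves equally) | CC1=CC[C@H]([C@H](O)C1=O)C(CO[Si](C)(C)C(C)(C)C)=C | intermediate
7 | 6-O-(2-methoxypropan-2-yl) (MOP) ether of 6 | CC1=CC[C@H]([C@H](OC(C)(C)OC)C1=O)C(CO[Si](C)(C)C(C)(C)C)=C | intermediate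
8 | acetaldehyde | CC=O | starting material
9 | lithium enolate of 7 (C1–OLi, C1=C6) | CC1=CC[C@H](C(OC(C)(C)OC)=C1O[Li])C(CO[Si](C)(C)C(C)(C)C)=C | intermediate
10 | aldol adduct, 6-(1-hydroxyethyl)-6-(MOP-oxy) enone, carbon arm anti and O6 syn to the C7 side chain, both carbinol epimers | CC1=CC[C@H]([C@](OC(C)(C)OC)(C(C)O)C1=O)C(CO[Si](C)(C)C(C)(C)C)=C | intermediate
11 | 6-vinyl-6-(MOP-oxy) enone | CC1=CC[C@H]([C@](OC(C)(C)OC)(C=C)C1=O)C(CO[Si](C)(C)C(C)(C)C)=C | intermediate
12 | linear trimethylsilyl dienol ether of 11 (C1–OTMS, C1=C10, C8=C9) | CC1=C(O[Si](C)(C)C)[C@@](OC(C)(C)OC)(C=C)[C@@H](C=C1)C(CO[Si](C)(C)C(C)(C)C)=C | intermediate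
13 | 8,9-epoxide of 12, oxygen anti to the C7 side chain | CC1=C(O[Si](C)(C)C)[C@@](OC(C)(C)OC)(C=C)[C@@H]([C@H]2O[C@@H]12)C(CO[Si](C)(C)C(C)(C)C)=C | intermediate
14 | 8-hydroxy enone, 8-OH anti to the C7 side chain | CC1=C[C@H](O)[C@H]([C@](OC(C)(C)OC)(C=C)C1=O)C(CO[Si](C)(C)C(C)(C)C)=C | intermediate
15 | N-methoxy-N-methylacetamide | CC(=O)N(C)OC | starting material
16 | lithium enolate of 15 | [Li]OC(=C)N(C)OC | intermediate
17 | C1 adduct: tertiary C1 carbinol bearing CH2C(O)N(OMe)Me, O1 cis to O6, C2 arm syn to the C6 vinyl group, 8-OH anti | CC1=C[C@H](O)[C@H]([C@](OC(C)(C)OC)(C=C)[C@]1(O)CC(=O)N(C)OC)C(CO[Si](C)(C)C(C)(C)C)=C | intermediate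
18 | 8-ketone of 17 | CC1=CC(=O)[C@H]([C@](OC(C)(C)OC)(C=C)[C@]1(O)CC(=O)N(C)OC)C(CO[Si](C)(C)C(C)(C)C)=C | intermediate
19 | 8-alcohol with 8-OH syn to the C7 side chain (8-epimer of 17) | CC1=C[C@@H](O)[C@H]([C@](OC(C)(C)OC)(C=C)[C@]1(O)CC(=O)N(C)OC)C(CO[Si](C)(C)C(C)(C)C)=C | intermediate
20 | 2-bromoprop-2-en-1-ol | C=C(Br)CO | starting material
21 | (2-bromoprop-2-enyloxy)(tert-butyl)diphenylsilane | C=C(Br)CO[Si](c1ccccc1)(c1ccccc1)C(C)(C)C | intermediate
22 | [3-(tert-butyldiphenylsilyloxy)prop-1-en-2-yl]lithium | [Li]C(=C)CO[Si](c1ccccc1)(c1ccccc1)C(C)(C)C | intermediate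
23 | seco-ring A enone: C1 carbinol bearing CH2C(=O)C(=CH2)CH2OTBDPS, C6 vinyl, 6-OMOP, 8-OH syn | CC1=C[C@@H](O)[C@H]([C@](OC(C)(C)OC)(C=C)[C@]1(O)CC(=O)C(=C)CO[Si](c1ccccc1)(c1ccccc1)C(C)(C)C)C(CO[Si](C)(C)C(C)(C)C)=C | intermediate
24 | cis-fused bicyclo[4.4.0]deca-4,9-dien-3-one: 1-OH, 6-OMOP, 8-OH, C15 OTBDPS, C12 OTBS | CC1=C[C@@H](O)[C@H]([C@]2(OC(C)(C)OC)C=C(CO[Si](c3ccccc3)(c3ccccc3)C(C)(C)C)C(=O)C[C@]12O)C(CO[Si](C)(C)C(C)(C)C)=C | intermediate
25 | tiglic acid, (E)-2-methylbut-2-enoic acid | C/C=C(\C)C(=O)O | starting material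
26 | tiglic 2,4,6-trichlorobenzoic anhydride | C/C=C(\C)C(=O)OC(=O)c1c(Cl)cc(Cl)cc1Cl | intermediate
27 | 8-tiglate of 24 | CC1=C[C@@H](OC(=O)/C(C)=C/C)[C@H]([C@]2(OC(C)(C)OC)C=C(CO[Si](c3ccccc3)(c3ccccc3)C(C)(C)C)C(=O)C[C@]12O)C(CO[Si](C)(C)C(C)(C)C)=C | intermediate
28 | 3-alcohol (3-OH cis to O1) still carrying the 6-MOP ether | CC1=C[C@@H](OC(=O)/C(C)=C/C)[C@H]([C@]2(OC(C)(C)OC)C=C(CO[Si](c3ccccc3)(c3ccccc3)C(C)(C)C)[C@@H](O)C[C@]12O)C(CO[Si](C)(C)C(C)(C)C)=C | intermediate
29 | 1,3,6-triol 8-tiglate | CC1=C[C@@H](OC(=O)/C(C)=C/C)[C@H]([C@]2(O)C=C(CO[Si](c3ccccc3)(c3ccccc3)C(C)(C)C)[C@@H](O)C[C@]12O)C(CO[Si](C)(C)C(C)(C)C)=C | intermediate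
30 | cleavage precursor: cis-1,6-dihydroxybicyclo[4.4.0]deca-4,9-diene, 3-acetate, 8-tiglate, C7 bearing CH2=C–CH2OTBS, O15 TBDPS | CC1=C[C@@H](OC(=O)/C(C)=C/C)[C@H]([C@]2(O)C=C(CO[Si](c3ccccc3)(c3ccccc3)C(C)(C)C)[C@@H](OC(C)=O)C[C@]12O)C(CO[Si](C)(C)C(C)(C)C)=C | intermediate
31 | (4Z,9Z)-cyclodeca-4,9-diene-1,6-dione, 3-acetate, 8-tiglate, O12 TBS, O15 TBDPS | O=C1/C=C(/CO[Si](c2ccccc2)(c2ccccc2)C(C)(C)C)[C@@H](OC(C)=O)CC(=O)/C(C)=C\[C@@H](OC(=O)/C(C)=C/C)[C@H]1C(=C)CO[Si](C)(C)C(C)(C)C | intermediate
32 | (1S,6R)-1,6-diol from 31 | O[C@@H]1/C=C(/CO[Si](c2ccccc2)(c2ccccc2)C(C)(C)C)[C@@H](OC(C)=O)C[C@H](O)/C(C)=C\[C@@H](OC(=O)/C(C)=C/C)[C@H]1C(=C)CO[Si](C)(C)C(C)(C)C | intermediate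
33 | 1,6,12-triol (O15 TBDPS) | O[C@@H]1/C=C(/CO[Si](c2ccccc2)(c2ccccc2)C(C)(C)C)[C@@H](OC(C)=O)C[C@H](O)/C(C)=C\[C@@H](OC(=O)/C(C)=C/C)[C@H]1C(=C)CO | intermediate
34 | 6,12-lactol (both C12 epimers) | C=C1C(O)O[C@@H]2/C=C(/CO[Si](c3ccccc3)(c3ccccc3)C(C)(C)C)[C@@H](OC(C)=O)C[C@H](O)/C(C)=C\[C@@H](OC(=O)/C(C)=C/C)[C@@H]12 | intermediate
35 | 15-O-TBDPS derivative of the target | C=C1C(=O)O[C@@H]2/C=C(/CO[Si](c3ccccc3)(c3ccccc3)C(C)(C)C)[C@@H](OC(C)=O)C[C@H](O)/C(C)=C\[C@@H](OC(=O)/C(C)=C/C)[C@@H]12 | intermediate
36 | target | C=C1C(=O)O[C@@H]2/C=C(/CO)[C@@H](OC(C)=O)C[C@H](O)/C(C)=C\[C@@H](OC(=O)/C(C)=C/C)[C@@H]12 | target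

**Step count and risks**

Total step count: 21. Longest linear sequence: 20 steps (steps 1–10 and 12–21, from (R)-carvone).

The three steps most likely to fail:

1. Step 17. What may go wrong: the cyclic lead diester forms slowly at the crowded, doubly tertiary ring-fusion glycol, so that the β-acyloxy dienedione sits for a long time with acetic acid and lead salts and eliminates or closes transannularly. Fallback: leave the two-electron diester pathway for a one-electron cleavage that needs no cyclic intermediate. The hypoiodite of either tertiary hydroxyl, made with PhI(OAc)2 and I2 under visible light at 0 °C, gives an alkoxyl radical whose β-scission breaks C1–C6 (the departing carbon radical is both allylic and α-hydroxy), and oxidation of that radical gives the second ketone. This sets out from 30 and comes back at 31, and no new compound lies on the way (F0).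

2. Step 18. What may go wrong: loss or reversal of facial control at the C6 carbonyl, where the branched C7 competes with the alkenyl C5 for the role of the large substituent, while C1 is reduced cleanly. Fallback: decouple the two carbinols. Dione 31 is reduced under the regime that serves C6 (the enantiomeric oxazaborolidine, or NaBH4/CeCl3 if the ring itself controls), accepting the wrong configuration at C1, to give 1-epi-diol F1. Methanolysis of the TBS ether (pyridinium p-toluenesulfonate, MeOH) gives 1-epi-triol F2, and TEMPO/PhI(OAc)2 gives, through 1-epi-lactol F3, the 1-epi-lactone F4, in which O6 is tied up. MnO2 then oxidises the one remaining allylic carbinol to 1-oxo lactone F5, and a CBS reduction of this single α-methyl enone with the (R)-catalyst, where large and small groups are unambiguous, comes back to the route at 35.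

3. Step 7. What may go wrong: attack of the oxidant on the silyloxy-bearing C1=C10 bond of 12 (hydroxylation at C10), or hydrolysis of the dienol ether back to 11, in place of oxidation at C8. Fallback: do without the dienol ether. Enone 11 is taken directly into the amide-enolate addition (conditions of step 8, with 16) to give 8-deoxy amide F6. The ring allylic methylene C8, the only one on ring B, is then oxidised to the enone by allylic C–H oxidation with Rh2(cap)4 (cap = caprolactamate) and t-BuOOH, which leaves tertiary alcohols alone. This sets out from 11 and comes back at 18.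

**Further compounds**

F0 | step 17 | none | none
F1 | step 18 | 1-epi-diol, (1R,6R)-1,6-diol | O[C@@H]1/C=C(/CO[Si](c2ccccc2)(c2ccccc2)C(C)(C)C)[C@@H](OC(C)=O)C[C@@H](O)/C(C)=C\[C@@H](OC(=O)/C(C)=C/C)[C@H]1C(=C)CO[Si](C)(C)C(C)(C)C
F2 | step 18 | 1-epi-triol | O[C@@H]1/C=C(/CO[Si](c2ccccc2)(c2ccccc2)C(C)(C)C)[C@@H](OC(C)=O)C[C@@H](O)/C(C)=C\[C@@H](OC(=O)/C(C)=C/C)[C@H]1C(=C)CO
F3 | step 18 | 1-epi-lactol | C=C1C(O)O[C@@H]2/C=C(/CO[Si](c3ccccc3)(c3ccccc3)C(C)(C)C)[C@@H](OC(C)=O)C[C@@H](O)/C(C)=C\[C@@H](OC(=O)/C(C)=C/C)[C@@H]12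
F4 | step 18 | 1-epi-lactone | C=C1C(=O)O[C@@H]2/C=C(/CO[Si](c3ccccc3)(c3ccccc3)C(C)(C)C)[C@@H](OC(C)=O)C[C@@H](O)/C(C)=C\[C@@H](OC(=O)/C(C)=C/C)[C@@H]12
F5 | step 18 | 1-oxo lactone | C=C1C(=O)O[C@@H]2/C=C(/CO[Si](c3ccccc3)(c3ccccc3)C(C)(C)C)[C@@H](OC(C)=O)CC(=O)/C(C)=C\[C@@H](OC(=O)/C(C)=C/C)[C@@H]12
F6 | step 7 | 8-deoxy amide | CC1=CC[C@H]([C@](OC(C)(C)OC)(C=C)[C@]1(O)CC(=O)N(C)OC)C(CO[Si](C)(C)C(C)(C)C)=C
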